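Set out the flasks and the readings first, then answer.

| setting | Thursday's | Friday's | Saturday's | maple | cedar | alder | elm |
|---|---|---|---|---|---|---|---|
| G | 0.050 M | 0.025 M | 0.10 M | 0.050 M (fed, over 2.0 h) | 0.050 M | 0.050 M | 0.050 M |
| L | 0.065 M | 0.065 M | 0.065 M | 0.0650 M | 0.0650 M | 0.0650 M (in portions, 2, over 2.0 h) | 0.0650 M (fed, over 2.0 h) |
| remark | run made earlier | run made earlier | run made earlier | all else is in the flask from the start; the feed brings no volume worth counting | everything together at the start | first portion at the start, last at 2.0 h | all else is in the flask from the start; the feed brings no volume worth counting |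
| time |  |  |  | 2.5 h | 2.5 h | 2.5 h | 2.5 h |

Thursday's run (percent of the G charged)

| time / h | Q / % | D / % |
|---|---|---|
| 0.200 | 0.3 | 2.3 |
| 0.333 | 0.7 | 5.0 |
| 0.500 | 1.9 | 9.4 |
| 0.667 | 5.0 | 13.8 |
| 1.00 | 11.6 | 19.3 |
| 1.50 | 21.1 | 25.0 |
| 2.50 | 35.3 | 29.6 |

Friday's run (percent of the G charged)

| time / min | Q / % | D / % |
|---|---|---|
| 6.00 | 0 | 0.5 |
| 20.0 | 0.4 | 5.6 |
| 30.0 | 1.0 | 10.9 |
| 50.0 | 4.5 | 19.7 |
| 80.0 | 10.7 | 30.5 |
| 90.0 | 12.6 | 32.4 |
| 120 | 18.0 | 37.3 |

Saturday's run (percent of the G charged)

| time / min | Q / % | D / % |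
|---|---|---|
| 10.0 | 0 | 1.7 |
| 15.0 | 1.1 | 2.7 |
| 20.0 | 1.8 | 4.2 |
| 30.0 | 4.7 | 7.5 |
| 50.0 | 12.5 | 12.2 |
| 80.0 | 26.2 | 15.0 |
| 120 | 40.2 | 15.4 |

(standard deviation of a reading: 0.3 percentage points)

- percentages count the G that a species holds: one Q counts as two
- the analysis behind the earlier runs scatters by 0.3 percentage points, standard deviation

1. the flask with the highest amount of Q, in percent of the G charged ("all alike" if they lie within 1.5 percentage points) (maple / cedar / alder / elm / all alike)
2. final Q, as a percentage of the G charged, in maple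
3. final Q, as a percentage of the G charged, in cedar
4. final Q, as a percentage of the G charged, in alder
5. final Q, as a percentage of the G charged, in elm

*What makes Q?* In each run D shows first and Q follows, as if a D has to meet a G.

*Put a number on it.* Between 1.00 h and 1.50 h, Thursday's run gains 9.5 percentage points of Q. D stands near 22.1%, and the remainder of the charge near 61.5%. One Q counts as two, so the meeting constant kQ reads 13.9 L mol⁻¹ h⁻¹.

*One lucky pair of readings?* Friday's run, with 0.025 M of G, reads 14.7 L mol⁻¹ h⁻¹ between 50.0 min and 80.0 min. Saturday's run, with 0.10 M, reads 15.0 L mol⁻¹ h⁻¹ over the same stretch.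

*Your remainder may hold things you cannot see.* It may, so kQ belongs to the remainder, and I use it that way.

*What do you carry to a new flask?* The turnover count n, 2·kQ·c_G·t, says how many points of Q a flask gains in time t per point of D standing, if the remainder were the full charge. For c_G as charged, n is 3.49 in cedar, which repeats Thursday's recipe, so I commit to that run's 35.3%.

*And maple?* Averaged over the time, maple has had 60.0% of its G fed in, so n falls to 2.09. Scaling Thursday's Q by that share gives me 21.2%, a little under the forecast's figure.

The forecast named cedar, with maple 22.2%, cedar 35.3%, alder 26.2% and elm 24.7%. Its ground was: “Keeping D or G low suppresses Q, so cedar is highest.”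

The simulation gives maple 24.6%, cedar 35.2%, alder 27.7% and elm 23.8%, so cedar ends highest.

    G ⇌ X (K = 2.30, k = 0.00230 s⁻¹)
    L → Z (k = 6.60 × 10⁻⁴ s⁻¹)
    X + Z → D (k = 0.00450 L mol⁻¹ s⁻¹)
    G + D → Q (k = 0.0140 L mol⁻¹ s⁻¹)
    D ⇌ E (K = 0.390, k = 2.50 × 10⁻⁴ s⁻¹)

The remainder held X and E beside G. In cedar at the end, Q over D stands at 1.18, a third of n. Taking away the way back from X to G shrinks the gap between cedar and elm from 11 points to 0.86 points, the largest single effect tried, though not the main reason. Cedar's neighbour with 0.013 M of G has n of 0.907, a quarter of cedar's, and its ratio of Q to D is also a quarter of cedar's, with Q at 12.9% against D at 47.8%.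

(The data are calculated with constants of no real substance.)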